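**Retrosynthetic overview**
- Feature: in rings F and G the ether carbons F-1 and G-1 each sit between two ring CH and para to the oxygen at position 4 of a 3,4,5-trioxygenated ring, which is the place of the carboxyl carbon in syringic and gallic acid. The ether links from the E-4 oxygen to F-1 and from the F-4 oxygen to G-1 are therefore cut back to the two ester links of an E–F–G didepside and made by twofold CO extrusion.
- The ether between D-6 and E-1 is cut by SNAr: the E-1 phenol displaces fluoride at D-6 of an A–B–C–D aldehyde whose formyl carbon sits on D-5 and is later exchanged for the D-5 hydroxyl (Baeyer–Villiger).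
- The three ethers joining ring A to B, B to C and C to D are cut by copper-catalysed couplings of 2,6-dimethoxyphenols with aryl bromides.
- No ring is formed: all seven benzene rings are bought. Order of union: G+F, then E, ester contraction; A+B, then C, then D; D–E union; cleavage of sixteen methyl ethers.

Key step: step 7

Remark on the chemistry: the target has no stereocentre. Rings are lettered A (2,4,6-trihydroxyphenoxy end) to G (3,4,5-trihydroxyphenoxy end). A ring position is written as ring letter, hyphen, locant (F-1 is carbon 1 of ring F). In rings B–G position 1 is the carbon whose ether oxygen points toward ring A, and in ring A position 1 is the ether carbon. All couplings and the handling of free polyphenols are assumed to be run under argon.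

**Route**

Step 1
Reactants: 1 syringic acid
Product: 2 benzyl syringate (benzyl 4-hydroxy-3,5-dimethoxybenzoate)
Conditions: BnBr, KHCO3, DMF, 40 °C
Reagents that add atoms: benzyl bromide, BrCc1ccccc1
Why: Carboxylate O-alkylation (SN2), in which hydrogencarbonate deprotonates only the carboxylic acid so that the phenol stays free.

Step 2
Reactants: 2 benzyl syringate; 3 3,4,5-trimethoxybenzoyl chloride
Product: 4 benzyl 3,5-dimethoxy-4-[(3,4,5-trimethoxybenzoyl)oxy]benzoate
Conditions: Et3N, DMAP (cat.), CH2Cl2, 0 °C to rt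
Reagents that add atoms: none
Why: DMAP-catalysed O-acylation of a phenol by an acid chloride, the acylpyridinium being reactive enough for the di-ortho-methoxy phenol.

Step 3
Reactants: 4 benzyl ester of the F–G depside
Product: 5 3,5-dimethoxy-4-[(3,4,5-trimethoxybenzoyl)oxy]benzoic acid
Conditions: H2 (1 atm), Pd/C, EtOAc, rt
Reagents that add atoms: none
Why: Hydrogenolysis of the benzyl ester, to which the aryl ester and the methyl ethers are inert.

Step 4
Reactants: 6 2,6-dimethoxy-1,4-benzoquinone
Product: 7 2,6-dimethoxybenzene-1,4-diol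
Conditions: H2 (1 atm), Pd/C, EtOAc, rt, filtered and concentrated under argon
Reagents that add atoms: none
Why: Catalytic hydrogenation of a quinone to its hydroquinone.

Step 5
Reactants: 7 2,6-dimethoxybenzene-1,4-diol
Product: 8 4-(benzyloxy)-2,6-dimethoxyphenol
Conditions: BnBr (1.0 equiv), K2CO3 (1.0 equiv), DMF, 0 °C to rt, argon
Reagents that add atoms: benzyl bromide, BrCc1ccccc1
Why: Williamson etherification, which should fall on the 4-hydroxyl because that hydroxyl is the more acidic and unhindered one while the 1-hydroxyl is flanked by two methoxy groups.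

Step 6
Reactants: 5 F–G depside acid; 8 4-(benzyloxy)-2,6-dimethoxyphenol
Product: 9 4-(benzyloxy)-2,6-dimethoxyphenyl 3,5-dimethoxy-4-[(3,4,5-trimethoxybenzoyl)oxy]benzoate (E–F–G didepside)
Conditions: DCC, DMAP (cat.), CH2Cl2, 0 °C to rt
Reagents that add atoms: none
Why: Steglich esterification, in which the unhindered carboxyl of 5 is activated as the O-acylisourea and passed by DMAP to the hindered phenol.

Step 7
Reactants: 9 E–F–G didepside
Product: 10 5-(benzyloxy)-1,3-dimethoxy-2-[3,5-dimethoxy-4-(3,4,5-trimethoxyphenoxy)phenoxy]benzene (E–F–G trimer, E-1 benzyl ether)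
Conditions: Ni(cod)2 (20 mol%), 3,4-bis(dicyclohexylphosphino)thiophene (dcypt, 40 mol%), K3PO4, m-xylene, 150 °C, slow argon stream
Reagents that add atoms: none
Why: Proposed new method: zerovalent nickel carrying the chelating, electron-rich bisphosphine should insert into each C(acyl)–O bond of 9 to give an acylnickel aryloxide, lose CO by de-insertion to an arylnickel aryloxide and turn over by C–O reductive elimination, so that both carbonyl carbons are excised and F-1 and G-1 become bonded directly to the oxygens on E-4 and F-4. The closest known reaction type is the nickel- or palladium-catalysed decarbonylative etherification of aryl azinecarboxylates with this ligand; a twofold extrusion on nitrogen-free, electron-rich benzoates of 2,6-dimethoxyphenols has not been shown, and here a flanking methoxy oxygen of each aryloxide is expected to take the chelating role of the azine nitrogen and hold the aryloxide on nickel through the CO loss. No ring is closed and no stereocentre is formed. The step needs insertion into the two acyl–oxygen bonds and not into aryl–OMe, aryl–O(acyl) or benzyl–O bonds; the acyl–oxygen bond is the weakest C–O bond present, the bidentate phosphine steers nickel to C(acyl)–O cleavage, and both aryl–O(acyl) carbons are shielded by two ortho methoxy groups. The ester between rings G and F, whose aryloxide carries the para carboxyl group, should react first, and the gas stream removes CO so that the catalyst is not held as a carbonyl complex.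

Step 8
Reactants: 10 E–F–G trimer benzyl ether
Product: 11 3,5-dimethoxy-4-[3,5-dimethoxy-4-(3,4,5-trimethoxyphenoxy)phenoxy]phenol (E–F–G phenol, free hydroxyl on E-1)
Conditions: H2 (1 atm), Pd/C, EtOAc–MeOH, rt
Reagents that add atoms: none
Why: Hydrogenolysis of the aryl benzyl ether, which leaves diaryl and methyl ethers untouched.

Step 9
Reactants: 12 4-bromo-2,6-dimethoxyphenol
Product: 13 2-(benzyloxy)-5-bromo-1,3-dimethoxybenzene
Conditions: BnBr, K2CO3, DMF, 60 °C
Reagents that add atoms: benzyl bromide, BrCc1ccccc1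
Why: Williamson etherification of the only hydroxyl group.

Step 10
Reactants: 14 2,4,6-trimethoxyphenol; 13 2-(benzyloxy)-5-bromo-1,3-dimethoxybenzene
Product: 15 2-(benzyloxy)-1,3-dimethoxy-5-(2,4,6-trimethoxyphenoxy)benzene (A–B benzyl ether)
Conditions: CuI (10 mol%), picolinic acid (20 mol%), K3PO4, DMSO, 100 °C, argon
Reagents that add atoms: none
Why: Ullmann-type copper-catalysed diaryl ether synthesis, for which the picolinate-ligated copper system accepts di-ortho-substituted phenols and the bromide carbon of 13 has no ortho substituent.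

Step 11
Reactants: 15 A–B benzyl ether
Product: 16 2,6-dimethoxy-4-(2,4,6-trimethoxyphenoxy)phenol (A–B phenol, free hydroxyl on B-4)
Conditions: H2 (1 atm), Pd/C, EtOAc–MeOH, rt
Reagents that add atoms: none
Why: Hydrogenolysis of the aryl benzyl ether.

Step 12
Reactants: 16 A–B phenol; 13 2-(benzyloxy)-5-bromo-1,3-dimethoxybenzene
Product: 17 2-(benzyloxy)-5-[2,6-dimethoxy-4-(2,4,6-trimethoxyphenoxy)phenoxy]-1,3-dimethoxybenzene (A–B–C benzyl ether)
Conditions: CuI (10 mol%), picolinic acid (20 mol%), K3PO4, DMSO, 100 °C, argon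
Reagents that add atoms: none
Why: Second Ullmann-type diaryl ether coupling of the same phenol class with the same bromide.

Step 13
Reactants: 17 A–B–C benzyl ether
Product: 18 4-[2,6-dimethoxy-4-(2,4,6-trimethoxyphenoxy)phenoxy]-2,6-dimethoxyphenol (A–B–C phenol, free hydroxyl on C-4)
Conditions: H2 (1 atm), Pd/C, EtOAc–MeOH, rt
Reagents that add atoms: none
Why: Hydrogenolysis of the aryl benzyl ether.

Step 14
Reactants: 18 A–B–C phenol; 19 1-bromo-2-fluoro-4,5-dimethoxybenzene
Product: 20 A–B–C–D fluoride: ring D is 2-fluoro-4,5-dimethoxyphenyl bound through D-1 to the oxygen on C-4 (methoxy on D-3 and D-4; fluorine on D-6; hydrogen on D-2 and D-5)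
Conditions: CuI (20 mol%), picolinic acid (40 mol%), K3PO4, DMSO, 110 °C, argon
Reagents that add atoms: none
Why: Ullmann-type diaryl ether coupling at the C–Br bond, the unactivated C–F bond being inert to phenoxide and copper under these conditions.

Step 15
Reactants: 20 A–B–C–D fluoride
Product: 21 A–B–C–D fluoro aldehyde: 3-(A–B–C-oxy)-2-fluoro-5,6-dimethoxybenzaldehyde (formyl on D-5, fluorine on D-6)
Conditions: LDA, THF, −78 °C; DMF, −78 to 0 °C; H2O
Reagents that add atoms: N,N-dimethylformamide, CN(C)C=O
Why: Directed ortho-metalation and formylation, in which the hydrogen on D-5, flanked by fluorine and a methoxy group, is the only proton acidic enough for LDA at −78 °C and the aryllithium is trapped by DMF before it can lose LiF.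

Step 16
Reactants: 21 A–B–C–D fluoro aldehyde; 11 E–F–G phenol
Product: 22 heptamer aldehyde: 2-(E–F–G-oxy)-3-(A–B–C-oxy)-5,6-dimethoxybenzaldehyde
Conditions: Cs2CO3, DMSO, 110 °C, argon
Reagents that add atoms: none
Why: SNAr (addition–elimination) in which the ortho formyl group stabilises the Meisenheimer adduct at D-6 and fluoride leaves, as in the known aryloxylation of 2-fluoro-alkoxybenzaldehydes, the phenoxide of 11 being unhindered at E-1.

Step 17
Reactants: 22 heptamer aldehyde
Product: 24 heptamer D-5 phenol (hexadecamethyl ether), via heptamer D-5 formate 23 (not isolated)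
Conditions: mCPBA, CH2Cl2, 0 °C to rt; wash (aq. NaHCO3); K2CO3 (cat.), MeOH, rt
Reagents that add atoms: meta-chloroperbenzoic acid, OOC(=O)c1cccc(Cl)c1
Why: Baeyer–Villiger (Dakin-type) oxidation, in which ring D with oxygen substituents on both carbons ortho to the formyl group migrates in preference to hydride and the aryl formate is then methanolysed.

Step 18
Reactants: 24 heptamer D-5 phenol
Product: 25 CNP0304148.0 (target, seventeen free hydroxyl groups)
Conditions: BBr3 (excess), CH2Cl2, −78 °C to rt, argon; H2O; Sephadex LH-20 with degassed solvents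
Reagents that add atoms: none
Why: Lewis-acid ether cleavage, in which bromide attacks the methyl group of each boron-complexed methoxy (SN2) while the diaryl ether links, having no sp3 carbon on oxygen, cannot be cleaved this way.

**Compound list**
1 | syringic acid | COc1cc(C(=O)O)cc(OC)c1O | starting material
2 | benzyl syringate | COc1cc(C(=O)OCc2ccccc2)cc(OC)c1O | intermediate
3 | 3,4,5-trimethoxybenzoyl chloride | COc1cc(C(Cl)=O)cc(OC)c1OC | starting material
4 | benzyl 3,5-dimethoxy-4-[(3,4,5-trimethoxybenzoyl)oxy]benzoate | COc1cc(C(=O)OCc2ccccc2)cc(OC)c1OC(=O)c1cc(OC)c(OC)c(OC)c1 | intermediate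
5 | 3,5-dimethoxy-4-[(3,4,5-trimethoxybenzoyl)oxy]benzoic acid | COc1cc(C(=O)O)cc(OC)c1OC(=O)c1cc(OC)c(OC)c(OC)c1 | intermediate
6 | 2,6-dimethoxy-1,4-benzoquinone | COC1=CC(=O)C=C(OC)C1=O | starting material
7 | 2,6-dimethoxybenzene-1,4-diol | COc1cc(O)cc(OC)c1O | intermediate
8 | 4-(benzyloxy)-2,6-dimethoxyphenol | COc1cc(OCc2ccccc2)cc(OC)c1O | intermediate
9 | E–F–G didepside, 4-(benzyloxy)-2,6-dimethoxyphenyl 3,5-dimethoxy-4-[(3,4,5-trimethoxybenzoyl)oxy]benzoate | COc1cc(OCc2ccccc2)cc(OC)c1OC(=O)c1cc(OC)c(OC(=O)c2cc(OC)c(OC)c(OC)c2)c(OC)c1 | intermediate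
10 | E–F–G trimer, E-1 benzyl ether | COc1cc(OCc2ccccc2)cc(OC)c1Oc1cc(OC)c(Oc2cc(OC)c(OC)c(OC)c2)c(OC)c1 | intermediate
11 | E–F–G phenol (free hydroxyl on E-1) | COc1cc(O)cc(OC)c1Oc1cc(OC)c(Oc2cc(OC)c(OC)c(OC)c2)c(OC)c1 | intermediate
12 | 4-bromo-2,6-dimethoxyphenol | COc1cc(Br)cc(OC)c1O | starting material
13 | 2-(benzyloxy)-5-bromo-1,3-dimethoxybenzene | COc1cc(Br)cc(OC)c1OCc1ccccc1 | intermediate
14 | 2,4,6-trimethoxyphenol | COc1cc(OC)c(O)c(OC)c1 | starting material
15 | A–B benzyl ether | COc1cc(OC)c(Oc2cc(OC)c(OCc3ccccc3)c(OC)c2)c(OC)c1 | intermediate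
16 | A–B phenol (free hydroxyl on B-4) | COc1cc(OC)c(Oc2cc(OC)c(O)c(OC)c2)c(OC)c1 | intermediate
17 | A–B–C benzyl ether | COc1cc(OC)c(Oc2cc(OC)c(Oc3cc(OC)c(OCc4ccccc4)c(OC)c3)c(OC)c2)c(OC)c1 | intermediate
18 | A–B–C phenol (free hydroxyl on C-4) | COc1cc(OC)c(Oc2cc(OC)c(Oc3cc(OC)c(O)c(OC)c3)c(OC)c2)c(OC)c1 | intermediate
19 | 1-bromo-2-fluoro-4,5-dimethoxybenzene | COc1cc(F)c(Br)cc1OC | starting material
20 | A–B–C–D fluoride | COc1cc(OC)c(Oc2cc(OC)c(Oc3cc(OC)c(Oc4cc(OC)c(OC)cc4F)c(OC)c3)c(OC)c2)c(OC)c1 | intermediate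
21 | A–B–C–D fluoro aldehyde | COc1cc(OC)c(Oc2cc(OC)c(Oc3cc(OC)c(Oc4cc(OC)c(OC)c(C=O)c4F)c(OC)c3)c(OC)c2)c(OC)c1 | intermediate
22 | heptamer aldehyde (formyl on D-5) | COc1cc(OC)c(Oc2cc(OC)c(Oc3cc(OC)c(Oc4cc(OC)c(OC)c(C=O)c4Oc4cc(OC)c(Oc5cc(OC)c(Oc6cc(OC)c(OC)c(OC)c6)c(OC)c5)c(OC)c4)c(OC)c3)c(OC)c2)c(OC)c1 | intermediate
23 | heptamer D-5 formate | COc1cc(OC)c(Oc2cc(OC)c(Oc3cc(OC)c(Oc4cc(OC)c(OC)c(OC=O)c4Oc4cc(OC)c(Oc5cc(OC)c(Oc6cc(OC)c(OC)c(OC)c6)c(OC)c5)c(OC)c4)c(OC)c3)c(OC)c2)c(OC)c1 | intermediate
24 | heptamer D-5 phenol, sixteen methyl ethers | COc1cc(OC)c(Oc2cc(OC)c(Oc3cc(OC)c(Oc4cc(OC)c(OC)c(O)c4Oc4cc(OC)c(Oc5cc(OC)c(Oc6cc(OC)c(OC)c(OC)c6)c(OC)c5)c(OC)c4)c(OC)c3)c(OC)c2)c(OC)c1 | intermediate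
25 | CNP0304148.0 | Oc1cc(O)c(Oc2cc(O)c(Oc3cc(O)c(Oc4cc(O)c(O)c(O)c4Oc4cc(O)c(Oc5cc(O)c(Oc6cc(O)c(O)c(O)c6)c(O)c5)c(O)c4)c(O)c3)c(O)c2)c(O)c1 | target

**Step count**
Total steps: 18. Longest linear sequence: 10 steps (12 to 25 through steps 9–18).

**Steps most likely to fail**

1. Step 7 (carries the new-method label). Nickel may fail to insert into the acyl–oxygen bonds of these electron-rich esters, may stop after one extrusion because CO stays bound, or aryloxide groups may exchange between molecules and scramble the ethers. The fallback uses known copper chemistry, sets out from 8 and 12 and comes back at 10. Phenol 12 is protected with chloromethyl methyl ether and iPr2NEt as 5-bromo-1,3-dimethoxy-2-(methoxymethoxy)benzene F1. Phenol 8 is coupled with it (CuI, picolinic acid, K3PO4, DMSO) to the E–F dimer MOM ether F2. HCl in MeOH frees the E–F phenol F3, and a second coupling under the same copper conditions with commercial 5-bromo-1,2,3-trimethoxybenzene gives 10.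

2. Step 14. Coupling of the di-ortho-substituted phenoxide with an electron-rich bromide may be slow, so that reductive loss of bromine and oxidative degradation of the phenoxide take over; steps 10 and 12 share this risk in a less crowded setting. The fallback sets out from 18 and comes back at 20. SNAr of 18 on commercial 4,5-difluoro-2-methoxybenzaldehyde (K2CO3, DMF, 90 °C), where only the fluorine para to the formyl group is activated, gives the A–B–C–D 4-formyl fluoride F4. mCPBA converts it to the aryl formate F5, K2CO3 in MeOH gives the D-4 phenol F6, and MeI with K2CO3 in acetone gives 20.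

3. Step 18. Cleavage of the sixteen methyl ethers may stay incomplete, and the electron-rich polyphenol may oxidise in air during work-up and purification. The fallback sets out from 24 and comes back at 25. Demethylation is run with AlBr3 and EtSH in CH2Cl2 (hard acid with soft nucleophile), and the crude polyphenol is acetylated at once with Ac2O and pyridine to the heptadecaacetate F7, which is stable to air and silica and can be purified. Acid-catalysed methanolysis (HCl from AcCl in degassed MeOH) and evaporation then release 25.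

**Further compounds**
F1 | step 7 | 5-bromo-1,3-dimethoxy-2-(methoxymethoxy)benzene | COCOc1c(OC)cc(Br)cc1OC
F2 | step 7 | E–F dimer, E-1 benzyl ether and F-4 MOM ether | COCOc1c(OC)cc(Oc2c(OC)cc(OCc3ccccc3)cc2OC)cc1OC
F3 | step 7 | 4-[4-(benzyloxy)-2,6-dimethoxyphenoxy]-2,6-dimethoxyphenol | Oc1c(OC)cc(Oc2c(OC)cc(OCc3ccccc3)cc2OC)cc1OC
F4 | step 14 | A–B–C–D 4-formyl fluoride, 4-(A–B–C-oxy)-5-fluoro-2-methoxybenzaldehyde | COc1cc(OC)c(Oc2cc(OC)c(Oc3cc(OC)c(Oc4cc(OC)c(C=O)cc4F)c(OC)c3)c(OC)c2)c(OC)c1
F5 | step 14 | A–B–C–D D-4 formate | COc1cc(OC)c(Oc2cc(OC)c(Oc3cc(OC)c(Oc4cc(OC)c(OC=O)cc4F)c(OC)c3)c(OC)c2)c(OC)c1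
F6 | step 14 | A–B–C–D D-4 phenol | COc1cc(OC)c(Oc2cc(OC)c(Oc3cc(OC)c(Oc4cc(OC)c(O)cc4F)c(OC)c3)c(OC)c2)c(OC)c1
F7 | step 18 | heptadecaacetate of 25 | CC(=O)Oc1cc(OC(C)=O)c(Oc2cc(OC(C)=O)c(Oc3cc(OC(C)=O)c(Oc4cc(OC(C)=O)c(OC(C)=O)c(OC(C)=O)c4Oc4cc(OC(C)=O)c(Oc5cc(OC(C)=O)c(Oc6cc(OC(C)=O)c(OC(C)=O)c(OC(C)=O)c6)c(OC(C)=O)c5)c(OC(C)=O)c4)c(OC(C)=O)c3)c(OC(C)=O)c2)c(OC(C)=O)c1
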